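## Structural features

The target is a tetrahydrofuran lignan. In the ring O1–C2–C3–C4–C5, ring A (3,4,5-trimethoxyphenyl) sits on C2, the hydroxymethyl carbon C7 on C3, and the exocyclic carbinol carbon C6 with ring B (3,4-dimethoxyphenyl) on C4; C5 is an unsubstituted methylene next to O1. Four stereocentres stand in a row: the three ring substituents are all-trans (2R,3S,4R), and C6 is S, which is syn to C3 along the chain C5–C4–C6. C2–O1 and C6–OH are both benzylic C–O bonds on electron-rich arenes, so late intermediates will not tolerate protic or Lewis acids, hydrogenolysis or electrophilic oxidants. C5 and C7 are two oxygenated methylenes on neighbouring carbons, each 1,4 to a benzylic oxygen, so an open-chain precursor with both free could close either of two tetrahydrofurans; C7 must stay masked until O1–C5 exists. The real difficulty is the stereochemical relay from one centre through C3 and C4 to the exocyclic C6, together with the differentiation of C5 from C7. The key step exploits the fact that the all-trans array C2–C3–C4 with C5 beside O1 is that of a γ-aryl butenolide (C5 as lactone carbonyl) after anti 1,4-addition of a C7 nucleophile at C3 and anti capture of the enolate at C4 by the C6 acyl group. The 2-acyl lactone so formed holds the C5 and C6 carbonyls 1,3 to each other, which later fixes C6 by chelation.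

## Logic of the disconnections

17 ⇒ 15. No skeletal bond is cut; the C7–O bond is traced back to a C7–Si bond. As a silyl group, the C7 oxygen is absent during every step that handles hydroxyl groups, which solves the C5/C7 problem without a protecting group. The forward step must oxidise C–Si with neither acid nor an electrophile.

15 ⇒ 13 (through 14). The O1–C5 bond is cut at the carbon that is not a stereocentre, so that the forward closure never touches the C2–O bond or its configuration. The gain is an open-chain triol whose C5 can be taken back to the carboxyl level. The forward step must activate the only primary hydroxyl beside two secondary benzylic ones and close the five-membered ring before any alkoxide attacks silicon.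

13 ⇒ 12. C5 is raised to the lactone carbonyl; no skeletal bond is cut. This re-ties O1 to C5 and makes C4 the α-carbon of a carbonyl group. The forward step is a hydride reduction that must leave C–Si and C6 alone.

12 ⇒ 11. The C6 carbinol is traced back to a ketone. One stereocentre disappears, C4 becomes an epimerisable centre between two carbonyls, and C4–C6 becomes an acylation bond. The forward step must deliver hydride to one face of the ketone to give the syn carbinol; the 1,3-dicarbonyl chelate is counted on for this.

11 ⇒ 6 + 8 + 9. C3–C7 and C4–C6 are cut in one operation, as a conjugate addition followed by acylation of the enolate. This is the largest gain of the route: two skeletal bonds and two stereocentres are removed, and only C2 remains as a stereocentre. The forward step needs 1,4-addition faster than loss of the acidic C2 hydrogen of 6, attack anti to ring A, and C-acylation anti to the new side chain. It also needs a silyl group on 8 that survives hydride and alkoxide. Phenyl rather than alkoxy is therefore placed on silicon: an Si–O bond would be cleaved by LiAlH4 and would tie up the C2, C5 or C6 hydroxyls of 13 as cyclic silyl ethers at the moment the C2 oxygen is needed for ring closure.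

8 ⇒ 7. The C–Mg bond is traced back to a C–Cl bond; 7 is commercial.

6 ⇒ 4 (through 5). The lactone C–O bond is cut and the cis double bond is traced back to a triple bond. The gain is a linear ynoate with a single carbinol centre. The forward step must be a cis-selective semi-reduction without base, since the C2 hydrogen of 6 is acidic.

4 ⇒ 1 + 2 (through 3). The C2–C3 bond is cut as a catalytic asymmetric alkynylation of an aromatic aldehyde. This sets the only stereocentre that is not made by relay and leads to two commercial compounds. The descriptor of this centre is S in 4 and R in 5 and 6 with the same spatial arrangement, because alkynyl outranks aryl and vinyl does not.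

## Other disconnections considered

Alternative 1: The cut is O1–C2 and C2–C3. C2 with ring A arrives as aldehyde 1, and the rest is in the homoallylic alcohol A1, an (E)-allylsilane that already carries C4 and the pivaloylated C6.
- Forward key step: A1 and 1 condense under a silyl triflate to an oxocarbenium ion O1=C2. C3 of the allylsilane attacks it (the cation develops at C7, β to silicon) to give the 3-vinyl tetrahydrofuran A2. Removal of the pivalate, oxidative cleavage of the vinyl group and reduction would finish.
- In its favour: the ring is closed in the key step, whereas the chosen plan closes no ring there and spends two later steps on O1–C5. Ring A enters late as a commercial aldehyde. The vinyl group is a more robust hydroxymethyl precursor than a C–Si bond. On these three points the alternative is the better plan.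
- Against it here: the oxocarbenium ion lies inside the forming five-membered ring (endo mode at the electrophile). This is less favourable than the six-membered chair of an ordinary Prins closure and competes with a 2-oxonia-Cope rearrangement that would erase C4. The cation comes from a strongly donor-substituted aldehyde and is a weak, reversible electrophile. The benzylic pivalate on ring B must survive the silyl triflate. C2 and C3 are set relative to C4 through a flexible transition state.
- Comparison: A1 needs the C4/C6 pair set beforehand in a separate stereoselective step, so the step count would be about equal to that of the chosen plan. The alternative is equal in convergence and better in ring formation and in the C7 precursor. It is weaker in how reliably the three ring centres are related; the chosen plan uses two anti additions on a rigid five-membered ring for this.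

Alternative 2: The cut is C4–C5. C5 enters at the formaldehyde level as the methylene of a methoxymethyl ether on the C2 oxygen of the acyclic ketone A3, which carries C2, C3 and the C7 oxygen as a triisopropylsilyl ether.
- Forward key step: with a silyl triflate and a hindered amine, A3 should give a silyl enol ether (C4=C6) and, by loss of methoxide, an O1=C5H2 oxocarbenium ion. Their union forms C4–C5 and gives the tetrahydrofuranyl ketone A4.
- In its favour: the ring is closed in the key step and C5 comes from the cheapest possible source. O1–C2 is never broken or re-formed, so no lactone reduction and re-etherification are needed. The C7 oxygen is an ordinary silyl ether, so no C–Si oxidation is needed. In the handling of C5 and C7 the alternative is the better plan. C4 in A4 is α to the ketone and can equilibrate to the all-trans isomer; on C4 the two plans are equal, since 11 has the same epimerisable position.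
- Against it here: the methoxymethyl ether sits on a benzylic oxygen next to electron-rich ring A. The Lewis acid can ionise C2–O instead of the acetal, and the O1=C5H2 cation can be intercepted by ring A in a Friedel–Crafts reaction. The closure is again endo at the oxocarbenium ion in a five-membered ring. Most important, A4 has lost the second carbonyl group, so the reduction that sets C6 can rely only on O1 as chelating partner or on open-chain induction from C4.
- Comparison: A3 needs its C2/C3 pair from a separate aldol-type step, so the step count would be similar. The alternative is better in economy of oxidation-state changes and equal on C4. It is weaker on C6 and on compatibility of the Lewis acid with the benzylic ether.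

Alternative 3: The cut is O1–C2 and C3–C4, which divides the molecule into its two arylpropanoid halves: the enal A5 (ring A, C2, C3, C7) and the nitroallylic alcohol A6 (ring B, C6, C4, C5, O1).
- Forward key step: under a diarylprolinol silyl ether catalyst, the iminium ion of A5 should take up the hydroxyl of A6 at C2 (oxa-Michael). The enamine so formed should add to the nitroalkene at C4 in a 5-exo-trig Michael closure to give the nitro aldehyde A7. Reduction of the aldehyde, a Nef reaction at C6 and reduction of the resulting ketone would complete the route.
- In its favour: it is by far the shortest and most convergent plan. It uses no organometallic reagent and no cryogenic step, and absolute configuration is under catalytic control. The ring and three ring stereocentres form in one operation by a favourable exo closure, and the epimerisable C3 aldehyde backs the trans arrangement thermodynamically. On step economy, convergence and mode of ring closure it is clearly the better plan.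
- Against it here: intermolecular oxa-Michael addition of an aliphatic alcohol to a β-aryl enal is reversible and not strongly favourable, so C2 is defined only through a dynamic equilibrium that feeds the cyclisation. The acceptor is a trisubstituted α-aryl nitroalkene, hindered at the carbon to be attacked. The nitronate is protonated without control, and C6 must in any case go from C–NO2 to C–OH. That needs a Nef reaction next to epimerisable centres and then reduction of a ketone that, as in Alternative 2, lacks the lactone carbonyl for chelation.
- Comparison: the alternative is equal on the all-trans ring and better on steps. It is weaker at C6, which is where the chosen plan is strongest.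

Key step: step 4

Assumption: the BINOL–titanium alkynylzinc addition is taken to follow the facial sense of the related dialkylzinc additions, so that (R)-BINOL leads to the (S)-alkynol 4; the ligand enantiomer is the only variable this affects.

## Route

Step 1
Reactants: 1 3,4,5-trimethoxybenzaldehyde; 2 methyl propiolate
Product: 4 methyl (S)-4-hydroxy-4-(3,4,5-trimethoxyphenyl)but-2-ynoate, via ethylzinc alkynide 3 (not isolated)
Conditions: 2, Et2Zn, (R)-BINOL (40 mol %), HMPA, CH2Cl2, rt; Ti(OiPr)4 (1 equiv); then 1, rt; aq. NH4Cl
Reagents that add atoms: none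
Why: Catalytic enantioselective alkynylzinc addition to an aldehyde: Et2Zn metalates 2 to 3, which is delivered within the chiral BINOL–titanate to the Re face of 1 and sets the carbinol centre (the later C2) as S. An aromatic aldehyde without α-hydrogen is the best substrate class for this reaction.

Step 2
Reactants: 4 methyl (S)-4-hydroxy-4-(3,4,5-trimethoxyphenyl)but-2-ynoate
Product: 6 (R)-5-(3,4,5-trimethoxyphenyl)furan-2(5H)-one, via hydroxy enoate 5 (not isolated)
Conditions: H2 (1 atm), Pd/CaCO3 poisoned with Pb(OAc)2, quinoline, EtOAc, rt; filter; PPTS (cat.), CH2Cl2, rt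
Reagents that add atoms: none
Why: cis-Semihydrogenation of the ynoate on lead-poisoned palladium gives the (Z)-γ-hydroxy enoate 5, whose hydroxyl and ester are held cis and lactonise under a trace of acid. The stereocentre is not touched, and base is excluded because the γ-hydrogen of 6 is benzylic and vinylogously acidic.

Step 3
Reactants: 7 (chloromethyl)dimethylphenylsilane
Product: 8 [(dimethylphenylsilyl)methyl]magnesium chloride (THF solution, titrated)
Conditions: Mg, BrCH2CH2Br (cat.), THF, 45 °C → rt
Reagents that add atoms: magnesium, [Mg]
Why: Grignard formation by insertion of magnesium into a primary α-silyl alkyl chloride. The phenyl group on silicon makes the later C–Si bond inert to LiAlH4 and to alkoxides, which an alkoxysilyl analogue would not be.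

Step 4
Reactants: 6 (R)-5-(3,4,5-trimethoxyphenyl)furan-2(5H)-one; 8 [(dimethylphenylsilyl)methyl]magnesium chloride; 9 3,4-dimethoxybenzoyl chloride
Product: 11 (3S,4R,5R)-3-(3,4-dimethoxybenzoyl)-4-{[dimethyl(phenyl)silyl]methyl}-5-(3,4,5-trimethoxyphenyl)dihydrofuran-2(3H)-one, via magnesium enolate 10 (not isolated)
Conditions: CuBr·SMe2 (20 mol %), THF–Me2S, −78 °C, 8 (1.3 equiv) added over 1 h; then 9 (1.5 equiv) added rapidly, −78 → −30 °C; aq. NH4Cl
Reagents that add atoms: none
Why: Transmetalation of 8 to a magnesium organocuprate, π-complexation to the enoate, C–C bond formation at C3 through a trivalent-copper intermediate and reductive elimination give the magnesium enolate 10 and return monovalent copper. The closest known reaction type is the copper-catalysed conjugate addition of silylmethyl Grignard reagents to unsaturated carbonyl compounds with trapping of the enolate, as practised on γ-substituted butenolides. No ring is closed. C3 is set by substrate control: the cuprate approaches the flat butenolide on the face opposite to ring A at C2, giving the 2,3-trans product. C4 is set when 10 is C-acylated by 9 on the face opposite to the new C3 side chain, and because C4 of 11 lies between two carbonyls it can equilibrate to the same 3,4-trans arrangement. The step needs 1,4-addition to win over 1,2-addition and over removal of the C2 hydrogen, which copper catalysis and slow addition of 8 at −78 °C should secure by keeping free Grignard reagent from accumulating. It also needs C- over O-acylation, favoured by the tightly bound magnesium counter-ion in THF, and acylation faster than proton transfer from 11 to 10, favoured by rapid addition of excess 9. The silylmethyl group serves as a hydroxymethyl anion equivalent and the lactone carbonyl is C5 at a higher oxidation level.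

Step 5
Reactants: 11 (3S,4R,5R)-3-(3,4-dimethoxybenzoyl)-4-{[dimethyl(phenyl)silyl]methyl}-5-(3,4,5-trimethoxyphenyl)dihydrofuran-2(3H)-one
Product: 12 (3S,4R,5R)-3-[(S)-(3,4-dimethoxyphenyl)(hydroxy)methyl]-4-{[dimethyl(phenyl)silyl]methyl}-5-(3,4,5-trimethoxyphenyl)dihydrofuran-2(3H)-one
Conditions: Zn(BH4)2, Et2O–CH2Cl2, −78 → 0 °C; aq. NH4Cl
Reagents that add atoms: none
Why: Chelation-controlled ketone reduction: zinc bridges the ketone and lactone carbonyl oxygens, and hydride enters on the face of the chelate where C4 carries its hydrogen, away from the C3 branch and its silylmethyl group. This should give the syn carbinol, C6 = S, and Zn(BH4)2 does not reduce the lactone at this temperature.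

Step 6
Reactants: 12 (3S,4R,5R)-3-[(S)-(3,4-dimethoxyphenyl)(hydroxy)methyl]-4-{[dimethyl(phenyl)silyl]methyl}-5-(3,4,5-trimethoxyphenyl)dihydrofuran-2(3H)-one
Product: 13 (1R,2R,3R)-3-[(S)-(3,4-dimethoxyphenyl)(hydroxy)methyl]-2-{[dimethyl(phenyl)silyl]methyl}-1-(3,4,5-trimethoxyphenyl)butane-1,4-diol
Conditions: LiAlH4, THF, 0 °C → rt; aq. NaOH work-up
Reagents that add atoms: none
Why: Hydride reduction of a lactone to the 1,4-diol. No stereocentre is affected, the free C6 hydroxyl is carried as its aluminate, and the C–SiMe2Ph bond is inert to LiAlH4.

Step 7
Reactants: 13 (1R,2R,3R)-3-[(S)-(3,4-dimethoxyphenyl)(hydroxy)methyl]-2-{[dimethyl(phenyl)silyl]methyl}-1-(3,4,5-trimethoxyphenyl)butane-1,4-diol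
Product: 15 (S)-(3,4-dimethoxyphenyl)[(3R,4R,5R)-4-{[dimethyl(phenyl)silyl]methyl}-5-(3,4,5-trimethoxyphenyl)tetrahydrofuran-3-yl]methanol, via primary tosylate 14 (not isolated)
Conditions: TsCl (1.05 equiv), pyridine, CH2Cl2, 0 °C; concentrate; NaH, THF, 0 °C → rt
Reagents that add atoms: none
Why: Selective sulfonylation of the only primary hydroxyl, then intramolecular Williamson etherification: the C2 alkoxide displaces the C5 tosylate in a 5-exo-tet closure, whereas the C6 alkoxide could only form an oxetane. O1–C5 is made without breaking any bond to a stereocentre, and THF at 0 °C is chosen because attack of alkoxide on the arylsilane is slow there.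

Step 8
Reactants: 15 (S)-(3,4-dimethoxyphenyl)[(3R,4R,5R)-4-{[dimethyl(phenyl)silyl]methyl}-5-(3,4,5-trimethoxyphenyl)tetrahydrofuran-3-yl]methanol
Product: 17 (S)-(3,4-dimethoxyphenyl)[(3R,4S,5R)-4-(hydroxymethyl)-5-(3,4,5-trimethoxyphenyl)tetrahydrofuran-3-yl]methanol (CNP0172668.1), via cyclic siloxane 16 (not isolated)
Conditions: KH, t-BuOOH, NMP, 0 °C → rt; then Bu4NF, 60 °C; aq. NH4Cl
Reagents that add atoms: tert-butyl hydroperoxide, CC(C)(C)OO
Why: Tamao–Fleming oxidation under basic, nucleophilic conditions: in the dipolar solvent the C6 alkoxide attacks silicon and expels phenyl as benzene to give the six-membered siloxane 16, whose Si–C7 bond is oxidised by tert-butylperoxide and fluoride with 1,2-shift of C7 from silicon to oxygen. C7 is not a stereocentre, and with no acid or electrophile present the electron-rich rings and both benzylic C–O bonds should survive.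

## Compound list

1 | 3,4,5-trimethoxybenzaldehyde | COc1cc(C=O)cc(OC)c1OC | starting material
2 | methyl propiolate | C#CC(=O)OC | starting material
3 | ethyl(3-methoxy-3-oxoprop-1-yn-1-yl)zinc | CC[Zn]C#CC(=O)OC | intermediate
4 | methyl (S)-4-hydroxy-4-(3,4,5-trimethoxyphenyl)but-2-ynoate | COC(=O)C#C[C@@H](O)c1cc(OC)c(OC)c(OC)c1 | intermediate
5 | methyl (R,Z)-4-hydroxy-4-(3,4,5-trimethoxyphenyl)but-2-enoate | COC(=O)/C=C\[C@@H](O)c1cc(OC)c(OC)c(OC)c1 | intermediate
6 | (R)-5-(3,4,5-trimethoxyphenyl)furan-2(5H)-one | O=C1C=C[C@H](c2cc(OC)c(OC)c(OC)c2)O1 | intermediate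
7 | (chloromethyl)dimethylphenylsilane | ClC[Si](C)(C)c1ccccc1 | starting material
8 | [(dimethylphenylsilyl)methyl]magnesium chloride | Cl[Mg]C[Si](C)(C)c1ccccc1 | intermediate
9 | 3,4-dimethoxybenzoyl chloride | COc1ccc(C(Cl)=O)cc1OC | starting material
10 | chloromagnesium (4R,5R)-4-{[dimethyl(phenyl)silyl]methyl}-5-(3,4,5-trimethoxyphenyl)-4,5-dihydrofuran-2-olate | Cl[Mg]OC1=C[C@@H](C[Si](C)(C)c2ccccc2)[C@H](c2cc(OC)c(OC)c(OC)c2)O1 | intermediate
11 | (3S,4R,5R)-3-(3,4-dimethoxybenzoyl)-4-{[dimethyl(phenyl)silyl]methyl}-5-(3,4,5-trimethoxyphenyl)dihydrofuran-2(3H)-one | COc1ccc(C(=O)[C@H]2C(=O)O[C@@H](c3cc(OC)c(OC)c(OC)c3)[C@@H]2C[Si](C)(C)c4ccccc4)cc1OC | intermediate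
12 | (3S,4R,5R)-3-[(S)-(3,4-dimethoxyphenyl)(hydroxy)methyl]-4-{[dimethyl(phenyl)silyl]methyl}-5-(3,4,5-trimethoxyphenyl)dihydrofuran-2(3H)-one | COc1ccc([C@@H](O)[C@H]2C(=O)O[C@@H](c3cc(OC)c(OC)c(OC)c3)[C@@H]2C[Si](C)(C)c4ccccc4)cc1OC | intermediate
13 | (1R,2R,3R)-3-[(S)-(3,4-dimethoxyphenyl)(hydroxy)methyl]-2-{[dimethyl(phenyl)silyl]methyl}-1-(3,4,5-trimethoxyphenyl)butane-1,4-diol | COc1ccc([C@@H](O)[C@@H](CO)[C@@H](C[Si](C)(C)c2ccccc2)[C@@H](O)c2cc(OC)c(OC)c(OC)c2)cc1OC | intermediate
14 | (2R,3R,4R)-2-[(S)-(3,4-dimethoxyphenyl)(hydroxy)methyl]-3-{[dimethyl(phenyl)silyl]methyl}-4-hydroxy-4-(3,4,5-trimethoxyphenyl)butyl 4-methylbenzenesulfonate | COc1ccc([C@@H](O)[C@@H](COS(=O)(=O)c2ccc(C)cc2)[C@@H](C[Si](C)(C)c2ccccc2)[C@@H](O)c2cc(OC)c(OC)c(OC)c2)cc1OC | intermediate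
15 | (S)-(3,4-dimethoxyphenyl)[(3R,4R,5R)-4-{[dimethyl(phenyl)silyl]methyl}-5-(3,4,5-trimethoxyphenyl)tetrahydrofuran-3-yl]methanol | COc1ccc([C@@H](O)[C@H]2CO[C@@H](c3cc(OC)c(OC)c(OC)c3)[C@@H]2C[Si](C)(C)c4ccccc4)cc1OC | intermediate
16 | cyclic siloxane: 2,2-dimethyl-1-oxa-2-silacyclohexane trans-fused to the tetrahydrofuran at C3–C4, in which the C6 oxygen (C6 still S, bearing ring B) is bonded to the silicon that holds C7 | COc1ccc([C@H]2O[Si](C)(C)C[C@H]3[C@H](c4cc(OC)c(OC)c(OC)c4)OC[C@H]23)cc1OC | intermediate
17 | (S)-(3,4-dimethoxyphenyl)[(3R,4S,5R)-4-(hydroxymethyl)-5-(3,4,5-trimethoxyphenyl)tetrahydrofuran-3-yl]methanol (CNP0172668.1) | COc1ccc([C@@H](O)[C@H]2CO[C@@H](c3cc(OC)c(OC)c(OC)c3)[C@@H]2CO)cc1OC | target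

## Step count and least certain steps

Total step count: 8. Longest linear sequence: 7 steps (steps 1, 2, 4, 5, 6, 7, 8); step 3 is a one-step branch that prepares the Grignard reagent.

Step 4 (key step). The most likely failure is proton transfer. The enolate 10 and any free Grignard reagent are bases, the C2 hydrogen of unreacted 6 is benzylic and vinylogously acidic, and 11 is far more acidic than the lactone from which 10 derives. Loss of the C2 hydrogen would erode enantiomeric purity or divert 6 to its β,γ-unsaturated isomer. Proton exchange between 11 and 10, or O-acylation, would stop the acylation short of completion. The fallback separates the two bond formations. Starting from 6, the copper-catalysed addition of 8 is run with Me3SiCl, which accelerates the 1,4-addition and removes the enolate as the silyl ketene acetal F1. Mild acidic work-up gives the lactone F2. F2 is enolised with LiN(SiMe3)2 at −78 °C and condensed with 3,4-dimethoxybenzaldehyde to the aldol F3 (new bond anti to the C3 side chain, carbinol epimers not separated). Oxidation of F3 with Dess–Martin periodinane returns to the route at 11.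

Step 8. The most likely failure is incomplete cleavage of the silicon–phenyl bond, or base-induced degradation in warm basic peroxide, because oxidising an arylsilane without an electrophile needs forcing conditions. The fallback carries C7 as a vinyl group. Starting from 6, CuBr·SMe2-catalysed addition of vinylmagnesium bromide and capture of the enolate F4 with 9 gives the vinyl keto lactone F5. The operations of steps 5 to 7 (Zn(BH4)2; LiAlH4; TsCl then NaH) lead through the hydroxy lactone F6, the triol F7 and the tosylate F8 to the vinyl tetrahydrofuran F9. Cleavage of the vinyl group with OsO4 (cat.), NaIO4 and 2,6-lutidine gives the aldehyde F10, which is reduced with NaBH4 in the same flask because C3 is epimerisable in F10. This comes back to the route at 17.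

Step 5. The most likely failure is insufficient facial selectivity, if reduction through a non-chelated conformer competes with the zinc chelate and gives the C6 epimer. The fallback replaces substrate control by catalyst control. Starting from 11, asymmetric transfer hydrogenation with RuCl[(S,S)-TsDPEN](p-cymene) and HCO2H–Et3N selects the face of the aryl ketone through the ligand and comes back to the route at 12; no new compound is made.

Step 1. The most likely failure is insufficient enantioselectivity, or the opposite sense of induction, with this electron-rich aldehyde and an alkyne that is also a Michael acceptor, together with competing ethyl transfer. The fallback takes the stereocentre from an enzymatic resolution and the ring from metathesis. Starting from 1, vinylmagnesium bromide gives the racemic allylic alcohol F11. Candida antarctica lipase B with vinyl acrylate should acylate the R enantiomer selectively, following the usual preference of this enzyme for aryl carbinols, to give the acrylate F12 at the cost of half the material. Ring-closing metathesis of F12 with second-generation Grubbs catalyst comes back to the route at 6 without any base and also bypasses step 2.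

## Further compounds

F1 | step 4 | trimethyl{[(4R,5R)-4-{[dimethyl(phenyl)silyl]methyl}-5-(3,4,5-trimethoxyphenyl)-4,5-dihydrofuran-2-yl]oxy}silane | C[Si](C)(C)OC1=C[C@@H](C[Si](C)(C)c2ccccc2)[C@H](c2cc(OC)c(OC)c(OC)c2)O1
F2 | step 4 | (4R,5R)-4-{[dimethyl(phenyl)silyl]methyl}-5-(3,4,5-trimethoxyphenyl)dihydrofuran-2(3H)-one | O=C1C[C@@H](C[Si](C)(C)c2ccccc2)[C@H](c2cc(OC)c(OC)c(OC)c2)O1
F3 | step 4 | (3S,4R,5R)-3-[(3,4-dimethoxyphenyl)(hydroxy)methyl]-4-{[dimethyl(phenyl)silyl]methyl}-5-(3,4,5-trimethoxyphenyl)dihydrofuran-2(3H)-one (both carbinol epimers) | COc1ccc(C(O)[C@H]2C(=O)O[C@@H](c3cc(OC)c(OC)c(OC)c3)[C@@H]2C[Si](C)(C)c4ccccc4)cc1OC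
F4 | step 8 | bromomagnesium (4R,5R)-5-(3,4,5-trimethoxyphenyl)-4-vinyl-4,5-dihydrofuran-2-olate | Br[Mg]OC1=C[C@@H](C=C)[C@H](c2cc(OC)c(OC)c(OC)c2)O1
F5 | step 8 | (3S,4R,5R)-3-(3,4-dimethoxybenzoyl)-5-(3,4,5-trimethoxyphenyl)-4-vinyldihydrofuran-2(3H)-one | COc1ccc(C(=O)[C@H]2C(=O)O[C@@H](c3cc(OC)c(OC)c(OC)c3)[C@@H]2C=C)cc1OC
F6 | step 8 | (3S,4R,5R)-3-[(S)-(3,4-dimethoxyphenyl)(hydroxy)methyl]-5-(3,4,5-trimethoxyphenyl)-4-vinyldihydrofuran-2(3H)-one | COc1ccc([C@@H](O)[C@H]2C(=O)O[C@@H](c3cc(OC)c(OC)c(OC)c3)[C@@H]2C=C)cc1OC
F7 | step 8 | (1R,2R,3R)-3-[(S)-(3,4-dimethoxyphenyl)(hydroxy)methyl]-1-(3,4,5-trimethoxyphenyl)-2-vinylbutane-1,4-diol | COc1ccc([C@@H](O)[C@@H](CO)[C@@H](C=C)[C@@H](O)c2cc(OC)c(OC)c(OC)c2)cc1OC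
F8 | step 8 | (2R,3R,4R)-2-[(S)-(3,4-dimethoxyphenyl)(hydroxy)methyl]-4-hydroxy-4-(3,4,5-trimethoxyphenyl)-3-vinylbutyl 4-methylbenzenesulfonate | COc1ccc([C@@H](O)[C@@H](COS(=O)(=O)c2ccc(C)cc2)[C@@H](C=C)[C@@H](O)c2cc(OC)c(OC)c(OC)c2)cc1OC
F9 | step 8 | (S)-(3,4-dimethoxyphenyl)[(3R,4R,5R)-5-(3,4,5-trimethoxyphenyl)-4-vinyltetrahydrofuran-3-yl]methanol | COc1ccc([C@@H](O)[C@H]2CO[C@@H](c3cc(OC)c(OC)c(OC)c3)[C@@H]2C=C)cc1OC
F10 | step 8 | (2R,3R,4R)-4-[(S)-(3,4-dimethoxyphenyl)(hydroxy)methyl]-2-(3,4,5-trimethoxyphenyl)tetrahydrofuran-3-carbaldehyde | COc1ccc([C@@H](O)[C@H]2CO[C@@H](c3cc(OC)c(OC)c(OC)c3)[C@@H]2C=O)cc1OC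
F0 | step 5 | none | none
F11 | step 1 | rac-1-(3,4,5-trimethoxyphenyl)prop-2-en-1-ol | C=CC(O)c1cc(OC)c(OC)c(OC)c1
F12 | step 1 | (R)-1-(3,4,5-trimethoxyphenyl)allyl acrylate | C=CC(=O)O[C@H](C=C)c1cc(OC)c(OC)c(OC)c1
A1 | alternative 1 | (S)-(3,4-dimethoxyphenyl)[(2R,3E)-1-hydroxy-5-(trimethylsilyl)pent-3-en-2-yl]methyl pivalate | COc1ccc([C@@H](OC(=O)C(C)(C)C)[C@@H](CO)/C=C/C[Si](C)(C)C)cc1OC
A2 | alternative 1 | (S)-(3,4-dimethoxyphenyl)[(3R,4R,5R)-5-(3,4,5-trimethoxyphenyl)-4-vinyltetrahydrofuran-3-yl]methyl pivalate | COc1ccc([C@@H](OC(=O)C(C)(C)C)[C@H]2CO[C@@H](c3cc(OC)c(OC)c(OC)c3)[C@@H]2C=C)cc1OC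
A3 | alternative 2 | (3S,4R)-1-(3,4-dimethoxyphenyl)-4-(methoxymethoxy)-3-{[(triisopropylsilyl)oxy]methyl}-4-(3,4,5-trimethoxyphenyl)butan-1-one | COCO[C@@H](c1cc(OC)c(OC)c(OC)c1)[C@H](CO[Si](C(C)C)(C(C)C)C(C)C)CC(=O)c1ccc(OC)c(OC)c1
A4 | alternative 2 | (3,4-dimethoxyphenyl)[(3R,4S,5R)-4-{[(triisopropylsilyl)oxy]methyl}-5-(3,4,5-trimethoxyphenyl)tetrahydrofuran-3-yl]methanone | COc1ccc(C(=O)[C@H]2CO[C@@H](c3cc(OC)c(OC)c(OC)c3)[C@@H]2CO[Si](C(C)C)(C(C)C)C(C)C)cc1OC
A5 | alternative 3 | (E)-3-(3,4,5-trimethoxyphenyl)acrylaldehyde | COc1cc(/C=C/C=O)cc(OC)c1OC
A6 | alternative 3 | (E)-3-(3,4-dimethoxyphenyl)-3-nitroprop-2-en-1-ol | COc1ccc(/C(=C\CO)[N+](=O)[O-])cc1OC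
A7 | alternative 3 | (2R,3R,4S)-4-[(3,4-dimethoxyphenyl)(nitro)methyl]-2-(3,4,5-trimethoxyphenyl)tetrahydrofuran-3-carbaldehyde (nitro-bearing carbon unassigned) | COc1ccc(C([N+](=O)[O-])[C@H]2CO[C@@H](c3cc(OC)c(OC)c(OC)c3)[C@@H]2C=O)cc1OC
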